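**Retrosynthetic overview**
1. Target 13 ⇐ global O-demethylation of phenol 12; the ring B 4-OH comes from an aldehyde by Baeyer–Villiger oxidation, so ring B is 5-bromovanillin and needs no protecting-group steps.
2. Ring B–O–ring C ether ⇐ Ullmann coupling of the AB bromo-aldehyde 9 with the CD phenol 6.
3. 9 ⇐ Chan–Lam O-arylation of 5-bromovanillin with 3,5-dimethoxyphenylboronic acid; 6 ⇐ Baeyer–Villiger oxidation of biaryl aldehyde 4.
4. 4 ⇐ Suzuki–Miyaura coupling of 3-bromo-2,4,6-trimethoxybenzaldehyde with 2,4,6-trimethoxyphenylboronic acid.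
5. No ring is built: the four benzene rings are bought and joined in the order C–D (biaryl), A–B (ether), AB–CD (ether).

Assumption: the target has no stereocentre and no stereogenic axis (the 2,4,6-trihydroxyphenyl ring is symmetric about the biaryl bond), so it is achiral and "single enantiomer" means the compound as drawn.

**Route**

Step 1
Reactants: 1 2,4,6-trimethoxybenzaldehyde
Product: 2 3-bromo-2,4,6-trimethoxybenzaldehyde
Conditions: NBS (1.05 equiv), MeCN, 0 °C to rt
Reagents that add atoms: N-bromosuccinimide (NBS), O=C1CCC(=O)N1Br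
Why: Electrophilic aromatic bromination, in which the only free positions (C3 and C5, equivalent) are each activated by two ortho and one para methoxy groups, so one equivalent of NBS gives a single monobromide.

Step 2
Reactants: 2 3-bromo-2,4,6-trimethoxybenzaldehyde; 3 (2,4,6-trimethoxyphenyl)boronic acid (2 equiv)
Product: 4 2,2',4,4',6,6'-hexamethoxybiphenyl-3-carbaldehyde
Conditions: Pd(OAc)2 (5 mol %), SPhos (10 mol %), K3PO4 (3 equiv), toluene/H2O 10:1, 100 °C, Ar
Reagents that add atoms: none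
Why: Suzuki–Miyaura coupling, in which the bulky electron-rich biarylphosphine drives oxidative addition and reductive elimination at the di-ortho-substituted bromide and excess boronic acid offsets protodeboronation; the aldehyde is inert and no stereogenic axis arises.

Step 3
Reactants: 4 2,2',4,4',6,6'-hexamethoxybiphenyl-3-carbaldehyde
Product: 6 2,2',4,4',6,6'-hexamethoxybiphenyl-3-ol, via aryl formate 5 (not isolated)
Conditions: mCPBA (1.3 equiv), CH2Cl2, 0 °C to rt; then K2CO3 (10 mol %), MeOH, rt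
Reagents that add atoms: 3-chloroperoxybenzoic acid (mCPBA), OOC(=O)c1cccc(Cl)c1
Why: Baeyer–Villiger (Dakin-type) oxidation, in which the 2,4,6-trioxygenated aryl group migrates in preference to hydride to give the aryl formate, which base-catalysed methanolysis converts to the phenol.

Step 4
Reactants: 7 3-bromo-4-hydroxy-5-methoxybenzaldehyde (5-bromovanillin); 8 (3,5-dimethoxyphenyl)boronic acid (2 equiv)
Product: 9 3-bromo-4-(3,5-dimethoxyphenoxy)-5-methoxybenzaldehyde
Conditions: Cu(OAc)2 (20 mol %), pyridine (3 equiv), 4 Å MS, CH2Cl2, O2 (1 atm), rt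
Reagents that add atoms: none
Why: Chan–Lam oxidative O-arylation, which proceeds at room temperature on 2,6-disubstituted acidic phenols and leaves the aryl bromide and the aldehyde untouched.

Step 5
Reactants: 9 3-bromo-4-(3,5-dimethoxyphenoxy)-5-methoxybenzaldehyde; 6 2,2',4,4',6,6'-hexamethoxybiphenyl-3-ol (1.3 equiv)
Product: 10 4-(3,5-dimethoxyphenoxy)-3-[(2,2',4,4',6,6'-hexamethoxybiphenyl-3-yl)oxy]-5-methoxybenzaldehyde
Conditions: CuI (20 mol %), picolinic acid (40 mol %), K3PO4 (2 equiv), DMSO, 100 °C, Ar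
Reagents that add atoms: none
Why: Ullmann-type C–O coupling with the CuI/picolinic acid system, which suits 2,6-disubstituted phenols and ortho-substituted aryl bromides; the formyl group makes ring B less electron-rich and survives the anhydrous phosphate base.

Step 6
Reactants: 10 4-(3,5-dimethoxyphenoxy)-3-[(2,2',4,4',6,6'-hexamethoxybiphenyl-3-yl)oxy]-5-methoxybenzaldehyde
Product: 12 4-(3,5-dimethoxyphenoxy)-3-[(2,2',4,4',6,6'-hexamethoxybiphenyl-3-yl)oxy]-5-methoxyphenol, via tetramer formate 11 (not isolated)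
Conditions: mCPBA (1.5 equiv), CH2Cl2, 0 °C to rt; then K2CO3 (10 mol %), MeOH, rt
Reagents that add atoms: 3-chloroperoxybenzoic acid (mCPBA), OOC(=O)c1cccc(Cl)c1
Why: Baeyer–Villiger oxidation of a 3,4,5-trioxygenated benzaldehyde, in which the para-aryloxy group favours aryl migration, so the formate and then the free ring B 4-OH of the target are obtained directly.

Step 7
Reactants: 12 4-(3,5-dimethoxyphenoxy)-3-[(2,2',4,4',6,6'-hexamethoxybiphenyl-3-yl)oxy]-5-methoxyphenol
Product: 13 3-[2-(3,5-dihydroxyphenoxy)-3,5-dihydroxyphenoxy]biphenyl-2,2',4,4',6,6'-hexol (target)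
Conditions: BBr3 (20 equiv), CH2Cl2, −78 °C to rt; then H2O, 0 °C; Ar, reversed-phase purification
Reagents that add atoms: none
Why: Lewis-acid-mediated ether cleavage, in which bromide attacks the methyl group of each boron-complexed aryl methyl ether (SN2) to free all nine phenols, while the diaryl ether and biaryl bonds are inert.

**Compound list**
1 | 2,4,6-trimethoxybenzaldehyde | COc1cc(OC)c(C=O)c(OC)c1 | starting material
2 | 3-bromo-2,4,6-trimethoxybenzaldehyde | COc1cc(OC)c(C=O)c(OC)c1Br | intermediate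
3 | (2,4,6-trimethoxyphenyl)boronic acid | COc1cc(OC)c(B(O)O)c(OC)c1 | starting material
4 | 2,2',4,4',6,6'-hexamethoxybiphenyl-3-carbaldehyde | COc1cc(OC)c(-c2c(OC)cc(OC)c(C=O)c2OC)c(OC)c1 | intermediate
5 | 2,2',4,4',6,6'-hexamethoxybiphenyl-3-yl formate | COc1cc(OC)c(-c2c(OC)cc(OC)c(OC=O)c2OC)c(OC)c1 | intermediate (not isolated)
6 | 2,2',4,4',6,6'-hexamethoxybiphenyl-3-ol | COc1cc(OC)c(-c2c(OC)cc(OC)c(O)c2OC)c(OC)c1 | intermediate
7 | 3-bromo-4-hydroxy-5-methoxybenzaldehyde (5-bromovanillin) | COc1cc(C=O)cc(Br)c1O | starting material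
8 | (3,5-dimethoxyphenyl)boronic acid | COc1cc(OC)cc(B(O)O)c1 | starting material
9 | 3-bromo-4-(3,5-dimethoxyphenoxy)-5-methoxybenzaldehyde | COc1cc(OC)cc(Oc2c(OC)cc(C=O)cc2Br)c1 | intermediate
10 | 4-(3,5-dimethoxyphenoxy)-3-[(2,2',4,4',6,6'-hexamethoxybiphenyl-3-yl)oxy]-5-methoxybenzaldehyde | COc1cc(OC)cc(Oc2c(OC)cc(C=O)cc2Oc2c(OC)cc(OC)c(-c3c(OC)cc(OC)cc3OC)c2OC)c1 | intermediate
11 | 4-(3,5-dimethoxyphenoxy)-3-[(2,2',4,4',6,6'-hexamethoxybiphenyl-3-yl)oxy]-5-methoxyphenyl formate | COc1cc(OC)cc(Oc2c(OC)cc(OC=O)cc2Oc2c(OC)cc(OC)c(-c3c(OC)cc(OC)cc3OC)c2OC)c1 | intermediate (not isolated)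
12 | 4-(3,5-dimethoxyphenoxy)-3-[(2,2',4,4',6,6'-hexamethoxybiphenyl-3-yl)oxy]-5-methoxyphenol | COc1cc(OC)cc(Oc2c(OC)cc(O)cc2Oc2c(OC)cc(OC)c(-c3c(OC)cc(OC)cc3OC)c2OC)c1 | intermediate
13 | 3-[2-(3,5-dihydroxyphenoxy)-3,5-dihydroxyphenoxy]biphenyl-2,2',4,4',6,6'-hexol | Oc1cc(O)cc(Oc2c(O)cc(O)cc2Oc2c(O)cc(O)c(-c3c(O)cc(O)cc3O)c2O)c1 | target

**Summary**
Total step count: 7 (convergent).
Longest linear sequence: 6 steps (steps 1, 2, 3, 5, 6, 7 from compound 1). The other branch is steps 4, 5, 6, 7 from compound 7.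

**Three steps most likely to fail**

Step 5 (Ullmann coupling to a tri-ortho-substituted diaryl ether; the hindered, oxidation-prone phenol 6 may react slowly, and at 100 °C the phenoxide could also displace the para-formyl-activated aryloxy group of 9). The fallback sets out from 9 and comes back at 10, and swaps the Ullmann substitution for an oxidative coupling at room temperature. Miyaura borylation of 9 (B2pin2, Pd(dppf)Cl2, KOAc, dioxane, 85 °C) gives 4-(3,5-dimethoxyphenoxy)-3-methoxy-5-(4,4,5,5-tetramethyl-1,3,2-dioxaborolan-2-yl)benzaldehyde F5. F5 is then joined to phenol 6 by Chan–Lam coupling (Cu(OAc)2, pyridine, 4 Å MS, CH2Cl2/MeCN, dry O2, rt) to give 10.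

Step 2 (tetra-ortho-methoxy biaryl; boronic acid 3 protodeboronates quickly under aqueous base). The fallback sets out from 2 and comes back at 4, and replaces the boron nucleophile by an organozinc that cannot protodeboronate. Aldehyde 2 is protected (ethylene glycol, TsOH, toluene, Dean–Stark) as 2-(3-bromo-2,4,6-trimethoxyphenyl)-1,3-dioxolane F1. Separately, 1,3,5-trimethoxybenzene is lithiated between two methoxy groups (n-BuLi, TMEDA, THF, 0 °C) to (2,4,6-trimethoxyphenyl)lithium F2, which ZnCl2 converts to (2,4,6-trimethoxyphenyl)zinc chloride F3. Negishi coupling of F1 with F3 (Pd2(dba)3, RuPhos, THF, 70 °C) gives 2-(2,2',4,4',6,6'-hexamethoxybiphenyl-3-yl)-1,3-dioxolane F4, and aqueous HCl in THF returns aldehyde 4.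

Step 7 (nine demethylations in one pot; incomplete cleavage and loss of the polar, air-sensitive decaphenol on purification are the main dangers). The fallback sets out from 12 and comes back at 13, and changes the isolation strategy to capture and release. The crude BBr3 product is not purified but peracetylated (Ac2O, pyridine, DMAP, rt) to the air-stable, silica-chromatographable decaacetate 3-[2-(3,5-diacetoxyphenoxy)-3,5-diacetoxyphenoxy]biphenyl-2,2',4,4',6,6'-hexayl hexaacetate F6. Partially methylated material is removed at this stage. Acid-catalysed methanolysis of F6 (HCl in MeOH, rt, Ar) then releases pure 13 on evaporation.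

**Further compounds**
F1 | step 2 | 2-(3-bromo-2,4,6-trimethoxyphenyl)-1,3-dioxolane | COc1cc(OC)c(C2OCCO2)c(OC)c1Br
F2 | step 2 | (2,4,6-trimethoxyphenyl)lithium | [Li]c1c(OC)cc(OC)cc1OC
F3 | step 2 | (2,4,6-trimethoxyphenyl)zinc chloride | Cl[Zn]c1c(OC)cc(OC)cc1OC
F4 | step 2 | 2-(2,2',4,4',6,6'-hexamethoxybiphenyl-3-yl)-1,3-dioxolane | COc1cc(OC)c(-c2c(OC)cc(OC)c(C3OCCO3)c2OC)c(OC)c1
F5 | step 5 | 4-(3,5-dimethoxyphenoxy)-3-methoxy-5-(4,4,5,5-tetramethyl-1,3,2-dioxaborolan-2-yl)benzaldehyde | COc1cc(OC)cc(Oc2c(OC)cc(C=O)cc2B3OC(C)(C)C(C)(C)O3)c1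
F6 | step 7 | 3-[2-(3,5-diacetoxyphenoxy)-3,5-diacetoxyphenoxy]biphenyl-2,2',4,4',6,6'-hexayl hexaacetate | CC(=O)Oc1cc(OC(C)=O)cc(Oc2c(OC(C)=O)cc(OC(C)=O)cc2Oc2c(OC(C)=O)cc(OC(C)=O)c(-c3c(OC(C)=O)cc(OC(C)=O)cc3OC(C)=O)c2OC(C)=O)c1
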